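**Retrosynthetic overview**

- The feruloyl ester is disconnected last at the acyl C–O bond, giving the (2R)-2-(hydroxymethyl)-2H-chromene and a phenol-protected ferulic acid.
- The C3=C4 double bond and the CH2OH group are traced back to a C4 ketone and a C2 methyl ester, with the 6-acetyl group masked as a dioxolane.
- The strategy rests on C2, the quaternary stereocentre bearing O1, CH3, a carboxyl-level CH2O carbon and C3H2. This is C2 of (R)-citramalic acid, whose C4 carboxyl becomes the C4 ketone on C4a. Ring B (O1, C2, C3, C4, C4a, C8a) is closed at C8a–O1 when the tertiary alkoxide displaces a fluoride ortho to that ketone.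
- The C4–C4a bond comes from a Negishi acylation of an arylzinc (from 4'-fluoro-3'-methoxyacetophenone via ketal, ortho-lithiation next to fluorine and iodination) with the acid chloride of citramalic acid acetonide.
- Ring order: ring A (benzene) is bought; ring B is the only ring formed (step 7).

Key step: step 7

Remark: chromene numbering is used for all intermediates. The CIP order at C2 (O1 > carboxyl-derived carbon > C3 > CH3) is the same in citramalic acid, every intermediate and the target, so the descriptor stays (R) throughout.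

**Route**

Step 1
Reactants: 1 4'-fluoro-3'-methoxyacetophenone
Product: 2 2-(4-fluoro-3-methoxyphenyl)-2-methyl-1,3-dioxolane
Conditions: ethylene glycol (3 equiv), TsOH·H2O (cat.), toluene, reflux, azeotropic removal of water
Reagents that add atoms: ethylene glycol, OCCO
Why: Acid-catalysed ketalisation masks the acetyl group against the organometallic and hydride steps that follow.

Step 2
Reactants: 2 2-(4-fluoro-3-methoxyphenyl)-2-methyl-1,3-dioxolane
Product: 4 2-(4-fluoro-3-iodo-5-methoxyphenyl)-2-methyl-1,3-dioxolane, via aryllithium 3 (not isolated)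
Conditions: n-BuLi (1.1 equiv), PMDTA (1.1 equiv), THF, −78 °C; then I2, THF, −78 °C to rt
Reagents that add atoms: iodine, II
Why: Directed ortho-metalation under acidity control (lithium saturated by PMDTA) should remove the proton next to fluorine, the most acidic ring C–H as in 2-fluoroanisole, and iodine traps the aryllithium at −78 °C before LiF can be lost to an aryne.

Step 3
Reactants: 5 (R)-citramalic acid
Product: 6 2-[(4R)-2,2,4-trimethyl-5-oxo-1,3-dioxolan-4-yl]acetic acid
Conditions: 2,2-dimethoxypropane, TsOH·H2O (cat.), rt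
Reagents that add atoms: 2,2-dimethoxypropane, COC(C)(C)OC
Why: Acetonide (dioxolanone) formation ties the tertiary hydroxyl to the adjacent carboxyl in a five-membered ring, as with malic acid, so only the C4 carboxyl stays free and no bond to the stereocentre is broken.

Step 4
Reactants: 6 2-[(4R)-2,2,4-trimethyl-5-oxo-1,3-dioxolan-4-yl]acetic acid
Product: 7 2-[(4R)-2,2,4-trimethyl-5-oxo-1,3-dioxolan-4-yl]acetyl chloride
Conditions: (COCl)2 (1.2 equiv), DMF (cat.), CH2Cl2, 0 °C to rt; evaporate, use crude
Reagents that add atoms: oxalyl chloride, ClC(=O)C(=O)Cl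
Why: Vilsmeier-type activation converts the free acid into the acid chloride under conditions that the dioxolanone tolerates.

Step 5
Reactants: 4 2-(4-fluoro-3-iodo-5-methoxyphenyl)-2-methyl-1,3-dioxolane and 7 2-[(4R)-2,2,4-trimethyl-5-oxo-1,3-dioxolan-4-yl]acetyl chloride
Product: 10 (5R)-5-{2-[2-fluoro-3-methoxy-5-(2-methyl-1,3-dioxolan-2-yl)phenyl]-2-oxoethyl}-2,2,5-trimethyl-1,3-dioxolan-4-one, via arylmagnesium chloride 8 (not isolated), via arylzinc chloride 9 (not isolated)
Conditions: 4, iPrMgCl·LiCl (1.0 equiv), THF, −20 °C; ZnCl2 (1.1 equiv), THF, 0 °C; then 7, Pd(PPh3)4 (5 mol %), THF, 0 °C to rt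
Reagents that add atoms: none
Why: Iodine–magnesium exchange and transmetalation give an arylzinc that ignores the dioxolanone and the product ketone but undergoes Negishi acylation with the acid chloride under the zerovalent palladium complex Pd(PPh3)4, forming the C4–C4a bond.

Step 6
Reactants: 10 (5R)-5-{2-[2-fluoro-3-methoxy-5-(2-methyl-1,3-dioxolan-2-yl)phenyl]-2-oxoethyl}-2,2,5-trimethyl-1,3-dioxolan-4-one
Product: 11 methyl (2R)-4-[2-fluoro-3-methoxy-5-(2-methyl-1,3-dioxolan-2-yl)phenyl]-2-hydroxy-2-methyl-4-oxobutanoate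
Conditions: NaOMe (0.1 equiv), MeOH–THF, −20 °C; AcOH quench
Reagents that add atoms: methanol, CO
Why: Methoxide-catalysed transesterification should open the activated dioxolanone (the hemiketal alkoxide then loses acetone) much faster than enolisation or aromatic substitution in cold methanol, and C2 is not touched.

Step 7
Reactants: 11 methyl (2R)-4-[2-fluoro-3-methoxy-5-(2-methyl-1,3-dioxolan-2-yl)phenyl]-2-hydroxy-2-methyl-4-oxobutanoate
Product: 12 methyl (2R)-8-methoxy-2-methyl-6-(2-methyl-1,3-dioxolan-2-yl)-4-oxochromane-2-carboxylate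
Conditions: K2CO3 (2 equiv), DMF, 0 °C to 15 °C; quench into cold pH 6 buffer as soon as 11 is consumed; crude taken directly into step 8
Reagents that add atoms: none
Why: K2CO3 reversibly deprotonates the tertiary hydroxyl (acidified by the geminal ester), the alkoxide adds to C8a ipso to fluorine to give a Meisenheimer anion delocalised onto the ortho C4 carbonyl, and loss of fluoride forms the C8a–O1 bond (addition–elimination SNAr). The closest known reaction type is the base-mediated cyclisation of 2-fluoroaryl β-hydroxy ketones to chroman-4-ones. Ring B (O1, C2, C3, C4, C4a, C8a) closes in a six-membered exo mode, the breaking C–F bond lying outside the new ring. No stereocentre is created, and C2 keeps the (R) configuration of citramalic acid because none of its four bonds is broken. The step needs cyclisation to beat retro-aldol cleavage of the aldolate and enolisation followed by retro-oxa-Michael opening of the product, either of which would erode C2. The ortho-acyl activation, the six-membered transition state, the low basicity of the α-ester alkoxide, a weak heterogeneous base at low temperature and immediate reduction of the crude ketone are relied on to secure this.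

Step 8
Reactants: 12 methyl (2R)-8-methoxy-2-methyl-6-(2-methyl-1,3-dioxolan-2-yl)-4-oxochromane-2-carboxylate
Product: 13 (2R)-2-(hydroxymethyl)-8-methoxy-2-methyl-6-(2-methyl-1,3-dioxolan-2-yl)chroman-4-ol (mixture of C4 epimers)
Conditions: LiAlH4 (2.5 equiv), THF, −20 °C to 0 °C, substrate added to the hydride; aqueous work-up
Reagents that add atoms: none
Why: Hydride reduction of ketone and ester removes the enolisable C4 carbonyl at once and so closes the retro-oxa-Michael channel, the ketal is inert, and the new C4 carbinol centre forms without control because it is destroyed in step 9.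

Step 9
Reactants: 13 (2R)-2-(hydroxymethyl)-8-methoxy-2-methyl-6-(2-methyl-1,3-dioxolan-2-yl)chroman-4-ol
Product: 15 1-[(2R)-2-(hydroxymethyl)-8-methoxy-2-methyl-2H-chromen-6-yl]ethanone, via chromene ketal alcohol 14 (not isolated)
Conditions: TsOH·H2O (10 mol %), toluene, 70 °C; then acetone–H2O, rt
Reagents that add atoms: water, O
Why: E1 dehydration of the 4-chromanol through the benzylic cation stabilised by the ortho ring oxygen gives the conjugated 2H-chromene, and acid hydrolysis of the dioxolane in wet acetone then releases the 6-acetyl group, with C2 not involved.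

Step 10
Reactants: 16 ferulic acid
Product: 17 (2E)-3-(4-acetoxy-3-methoxyphenyl)prop-2-enoic acid
Conditions: NaOH (2 equiv, aq.), Ac2O (1.2 equiv), 0 °C; then HCl to pH 2
Reagents that add atoms: acetic anhydride, CC(=O)OC(C)=O
Why: Schotten–Baumann acetylation of the phenoxide blocks the phenol so that it cannot compete as a nucleophile in the esterification.

Step 11
Reactants: 17 (2E)-3-(4-acetoxy-3-methoxyphenyl)prop-2-enoic acid and 15 1-[(2R)-2-(hydroxymethyl)-8-methoxy-2-methyl-2H-chromen-6-yl]ethanone
Product: 19 [(2R)-6-acetyl-8-methoxy-2-methyl-2H-chromen-2-yl]methyl (2E)-3-(4-acetoxy-3-methoxyphenyl)prop-2-enoate, via 4-acetoxy-3-methoxycinnamoyl chloride 18 (not isolated)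
Conditions: 17, (COCl)2, DMF (cat.), CH2Cl2, 0 °C to rt, evaporate; then 15, Et3N (2 equiv), DMAP (cat.), CH2Cl2, 0 °C to rt
Reagents that add atoms: none
Why: DMAP-catalysed acylation by the acid chloride is chosen because the neopentyl-type primary alcohol reacts as the nucleophile at an acyl carbon, where its hindrance matters little, and the E alkene and C2 are untouched.

Step 12
Reactants: 19 [(2R)-6-acetyl-8-methoxy-2-methyl-2H-chromen-2-yl]methyl (2E)-3-(4-acetoxy-3-methoxyphenyl)prop-2-enoate
Product: 20 [(2R)-6-acetyl-8-methoxy-2-methyl-2H-chromen-2-yl]methyl (2E)-3-(4-hydroxy-3-methoxyphenyl)prop-2-enoate (CNP0168033.1)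
Conditions: pyrrolidine (3 equiv), THF, 0 °C to rt, short contact; dilute HCl wash
Reagents that add atoms: none
Why: Aminolysis of the phenolic acetate should be far faster than attack on the hindered alkyl cinnamate or conjugate addition, so the phenol is released selectively.

**Compound list**

1 | 4'-fluoro-3'-methoxyacetophenone | CC(=O)c1ccc(F)c(OC)c1 | starting material
2 | 2-(4-fluoro-3-methoxyphenyl)-2-methyl-1,3-dioxolane | CC1(OCCO1)c1ccc(F)c(OC)c1 | intermediate
3 | [2-fluoro-3-methoxy-5-(2-methyl-1,3-dioxolan-2-yl)phenyl]lithium (formed in the flask) | CC1(OCCO1)c1cc([Li])c(F)c(OC)c1 | intermediate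
4 | 2-(4-fluoro-3-iodo-5-methoxyphenyl)-2-methyl-1,3-dioxolane | CC1(OCCO1)c1cc(I)c(F)c(OC)c1 | intermediate
5 | (R)-citramalic acid | OC(=O)[C@@](O)(C)CC(=O)O | starting material
6 | 2-[(4R)-2,2,4-trimethyl-5-oxo-1,3-dioxolan-4-yl]acetic acid | OC(=O)C[C@@]1(C)OC(C)(C)OC1=O | intermediate
7 | 2-[(4R)-2,2,4-trimethyl-5-oxo-1,3-dioxolan-4-yl]acetyl chloride | ClC(=O)C[C@@]1(C)OC(C)(C)OC1=O | intermediate
8 | [2-fluoro-3-methoxy-5-(2-methyl-1,3-dioxolan-2-yl)phenyl]magnesium chloride (formed in the flask) | CC1(OCCO1)c1cc([Mg]Cl)c(F)c(OC)c1 | intermediate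
9 | [2-fluoro-3-methoxy-5-(2-methyl-1,3-dioxolan-2-yl)phenyl]zinc chloride (formed in the flask) | CC1(OCCO1)c1cc([Zn]Cl)c(F)c(OC)c1 | intermediate
10 | (5R)-5-{2-[2-fluoro-3-methoxy-5-(2-methyl-1,3-dioxolan-2-yl)phenyl]-2-oxoethyl}-2,2,5-trimethyl-1,3-dioxolan-4-one | CC1(OCCO1)c1cc(C(=O)C[C@@]2(C)OC(C)(C)OC2=O)c(F)c(OC)c1 | intermediate
11 | methyl (2R)-4-[2-fluoro-3-methoxy-5-(2-methyl-1,3-dioxolan-2-yl)phenyl]-2-hydroxy-2-methyl-4-oxobutanoate | COC(=O)[C@@](O)(C)CC(=O)c1cc(C2(C)OCCO2)cc(OC)c1F | intermediate
12 | methyl (2R)-8-methoxy-2-methyl-6-(2-methyl-1,3-dioxolan-2-yl)-4-oxochromane-2-carboxylate | COC(=O)[C@@]1(C)CC(=O)c2cc(C3(C)OCCO3)cc(OC)c2O1 | intermediate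
13 | (2R)-2-(hydroxymethyl)-8-methoxy-2-methyl-6-(2-methyl-1,3-dioxolan-2-yl)chroman-4-ol (C4 epimers) | OC[C@@]1(C)CC(O)c2cc(C3(C)OCCO3)cc(OC)c2O1 | intermediate
14 | [(2R)-8-methoxy-2-methyl-6-(2-methyl-1,3-dioxolan-2-yl)-2H-chromen-2-yl]methanol (formed in the flask) | OC[C@@]1(C)C=Cc2cc(C3(C)OCCO3)cc(OC)c2O1 | intermediate
15 | 1-[(2R)-2-(hydroxymethyl)-8-methoxy-2-methyl-2H-chromen-6-yl]ethanone | OC[C@@]1(C)C=Cc2cc(C(C)=O)cc(OC)c2O1 | intermediate
16 | ferulic acid | COc1cc(/C=C/C(=O)O)ccc1O | starting material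
17 | (2E)-3-(4-acetoxy-3-methoxyphenyl)prop-2-enoic acid | COc1cc(/C=C/C(=O)O)ccc1OC(C)=O | intermediate
18 | (2E)-3-(4-acetoxy-3-methoxyphenyl)prop-2-enoyl chloride (formed in the flask) | COc1cc(/C=C/C(Cl)=O)ccc1OC(C)=O | intermediate
19 | [(2R)-6-acetyl-8-methoxy-2-methyl-2H-chromen-2-yl]methyl (2E)-3-(4-acetoxy-3-methoxyphenyl)prop-2-enoate | COc1cc(/C=C/C(=O)OC[C@@]2(C)C=Cc3cc(C(C)=O)cc(OC)c3O2)ccc1OC(C)=O | intermediate
20 | [(2R)-6-acetyl-8-methoxy-2-methyl-2H-chromen-2-yl]methyl (2E)-3-(4-hydroxy-3-methoxyphenyl)prop-2-enoate | COc1cc(/C=C/C(=O)OC[C@@]2(C)C=Cc3cc(C(C)=O)cc(OC)c3O2)ccc1O | target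

**Step count**

Total steps: 12. Longest linear sequence: 9 (steps 1, 2, 5, 6, 7, 8, 9, 11, 12; the citramalic branch through steps 3 and 4 is equally long).

**Steps most likely to fail**

Step 7. The aldolate may fragment by retro-aldol, or the product may enolise and ring-open by retro-oxa-Michael; either erodes the C2 configuration. Substitution on the electron-rich ring may also be too slow to outrun these. The fallback sets out from 11 and returns at 15; it keeps the C8a–O1 closure but removes the C4 carbonyl first, so neither fragmentation is possible.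
- LiAlH4 in THF at 0 °C should reduce ketone and ester to (2R)-4-[2-fluoro-3-methoxy-5-(2-methyl-1,3-dioxolan-2-yl)phenyl]-2-methylbutane-1,2,4-triol F1.
- PPTS in wet acetone should unmask the acetyl group, giving 1-{4-fluoro-3-methoxy-5-[(3R)-1,3,4-trihydroxy-3-methylbutyl]phenyl}ethanone F2, in which fluorine is now para to a ketone.
- TrCl, Et3N and DMAP in CH2Cl2 should tritylate only the primary hydroxyl, giving 1-{3-[(3R)-1,3-dihydroxy-3-methyl-4-(trityloxy)butyl]-4-fluoro-5-methoxyphenyl}ethanone F3.
- KOtBu in THF at 0 °C to rt should close ring B by SNAr activated by the para-acetyl group (the secondary alkoxide cannot cyclise), giving 1-[(2R)-4-hydroxy-8-methoxy-2-methyl-2-(trityloxymethyl)chroman-6-yl]ethanone F4.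
- TsOH·H2O in toluene at 70 °C and then wet acetone should dehydrate C4 and cleave the trityl ether to give 15.

Step 9. The benzylic cation may be captured by the free primary hydroxyl to give a bridged ether instead of eliminating. Hot acid may also ionise the allylic C2–O1 bond of the chromene and erode configuration. The fallback sets out from 13 and returns at 15.
- TBSCl and imidazole in DMF at 0 °C should silylate the primary hydroxyl, giving (2R)-2-{[tert-butyl(dimethyl)silyl]oxymethyl}-8-methoxy-2-methyl-6-(2-methyl-1,3-dioxolan-2-yl)chroman-4-ol F5.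
- MsCl and Et3N in CH2Cl2 at 0 °C to rt (DBU if needed) should eliminate the benzylic mesylate under basic conditions, giving tert-butyl{[(2R)-8-methoxy-2-methyl-6-(2-methyl-1,3-dioxolan-2-yl)-2H-chromen-2-yl]methoxy}dimethylsilane F6.
- Dilute aqueous HCl in THF at rt should remove the silyl ether and the ketal to give 15.

Step 2. Metalation may occur at the position between the methoxy group and the ketal-bearing carbon, or the aryllithium may lose LiF to an aryne. The fallback sets out from 2 and returns at 4.
- C–H borylation with [Ir(OMe)(cod)]2, 4,4'-di-tert-butyl-2,2'-bipyridine and B2pin2 in THF at 60 °C is governed by sterics. It should reach only the C–H flanked by fluorine and hydrogen, giving 2-[2-fluoro-3-methoxy-5-(2-methyl-1,3-dioxolan-2-yl)phenyl]-4,4,5,5-tetramethyl-1,3,2-dioxaborolane F7.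
- Ipso-iododeboronation with NaI and chloramine-T (TsNClNa) in THF–H2O at rt should then give 4.

**Further compounds**

F1 | step 7 | (2R)-4-[2-fluoro-3-methoxy-5-(2-methyl-1,3-dioxolan-2-yl)phenyl]-2-methylbutane-1,2,4-triol | OC[C@@](O)(C)CC(O)c1cc(C2(C)OCCO2)cc(OC)c1F
F2 | step 7 | 1-{4-fluoro-3-methoxy-5-[(3R)-1,3,4-trihydroxy-3-methylbutyl]phenyl}ethanone | OC[C@@](O)(C)CC(O)c1cc(C(C)=O)cc(OC)c1F
F3 | step 7 | 1-{3-[(3R)-1,3-dihydroxy-3-methyl-4-(trityloxy)butyl]-4-fluoro-5-methoxyphenyl}ethanone | C(c1ccccc1)(c1ccccc1)(c1ccccc1)OC[C@@](O)(C)CC(O)c1cc(C(C)=O)cc(OC)c1F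
F4 | step 7 | 1-[(2R)-4-hydroxy-8-methoxy-2-methyl-2-(trityloxymethyl)chroman-6-yl]ethanone | C(c1ccccc1)(c1ccccc1)(c1ccccc1)OC[C@@]1(C)CC(O)c2cc(C(C)=O)cc(OC)c2O1
F5 | step 9 | (2R)-2-{[tert-butyl(dimethyl)silyl]oxymethyl}-8-methoxy-2-methyl-6-(2-methyl-1,3-dioxolan-2-yl)chroman-4-ol | CC(C)(C)[Si](C)(C)OC[C@@]1(C)CC(O)c2cc(C3(C)OCCO3)cc(OC)c2O1
F6 | step 9 | tert-butyl{[(2R)-8-methoxy-2-methyl-6-(2-methyl-1,3-dioxolan-2-yl)-2H-chromen-2-yl]methoxy}dimethylsilane | CC(C)(C)[Si](C)(C)OC[C@@]1(C)C=Cc2cc(C3(C)OCCO3)cc(OC)c2O1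
F7 | step 2 | 2-[2-fluoro-3-methoxy-5-(2-methyl-1,3-dioxolan-2-yl)phenyl]-4,4,5,5-tetramethyl-1,3,2-dioxaborolane | CC1(OCCO1)c1cc(B2OC(C)(C)C(C)(C)O2)c(F)c(OC)c1
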